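**Retrosynthetic overview**

- The plan rests on ring A: C5, C6, C7 and C8 each carry oxygen, so the C4a–C8a edge can be supplied by 3,4,5,6-tetramethoxybenzyne, whose two reactive carbons are equivalent.
- Target 22 comes from 3-hydroxyflavone 21 by cleaving the two benzyl ethers of ring B and the 5-O-methyl group; 21 comes from flavone 19 by oxidation at C3.
- Ring C is formed last and in one operation: bonds C8a–O1, C4a–C4 and O1–C2 arise when the aryne from silyl triflate 11 inserts into the acyl C–O bond of arylpropiolic acid 16 and the phenoxide closes onto the ynone.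
- Silyl triflate 11 is built from 2,3,4-trimethoxybenzaldehyde 1 through 1,2,3,4-tetramethoxybenzene 4 and phenol 7 (bromination, retro-Brook shift, triflation).
- Acid 16 comes from 3,4-bis(benzyloxy)benzaldehyde 12 by Corey–Fuchs homologation with a CO2 quench; rings A and B are bought as arenes.

Key step: step 8

Remark: the target is achiral. The only stereocentres on the way are the two of epoxide 20, which forms as a racemate and loses both in the same step; its SMILES shows one enantiomer.

**Route**

Step 1
Reactants: 1 2,3,4-trimethoxybenzaldehyde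
Product: 3 2,3,4-trimethoxyphenol, via 2,3,4-trimethoxyphenyl formate 2 (not isolated)
Conditions: 30% aq H2O2, H2SO4 (cat.), MeOH, rt
Reagents that add atoms: hydrogen peroxide, OO
Why: Dakin oxidation by the Baeyer–Villiger pathway, in which the electron-rich aryl group migrates to oxygen to give formate 2, which the acidic methanol cleaves to the phenol.

Step 2
Reactants: 3 2,3,4-trimethoxyphenol
Product: 4 1,2,3,4-tetramethoxybenzene
Conditions: MeI, K2CO3, acetone, reflux
Reagents that add atoms: iodomethane, CI
Why: Williamson O-methylation of the phenoxide by SN2 attack on iodomethane, with no other nucleophilic site in the molecule.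

Step 3
Reactants: 4 1,2,3,4-tetramethoxybenzene
Product: 7 2,3,4,5-tetramethoxyphenol, via aryllithium 5 (not isolated), via lithium aryltrimethoxyborate 6 (not isolated)
Conditions: n-BuLi, TMEDA, THF, 0 °C; B(OMe)3, −78 °C → rt; then AcOH, 30% aq H2O2, 0 °C → rt
Reagents that add atoms: hydrogen peroxide, OO
Why: Directed ortho-metalation at one of the two equivalent ring hydrogens (each ortho to a methoxy group), borylation, and oxidative 1,2-shift of the aryl group from boron to oxygen under acidic peroxide, which spares the electron-rich phenol from basic air oxidation.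

Step 4
Reactants: 7 2,3,4,5-tetramethoxyphenol
Product: 8 2-bromo-3,4,5,6-tetramethoxyphenol
Conditions: NBS, CH2Cl2, −78 °C → 0 °C, dark
Reagents that add atoms: N-bromosuccinimide, O=C1CCC(=O)N1Br
Why: Electrophilic aromatic bromination at the only free ring position, which lies ortho to the hydroxyl group, under cold anhydrous conditions that disfavour oxidation of the para-methoxyphenol.

Step 5
Reactants: 8 2-bromo-3,4,5,6-tetramethoxyphenol
Product: 11 3,4,5,6-tetramethoxy-2-(trimethylsilyl)phenyl trifluoromethanesulfonate, via aryl trimethylsilyl ether 9 (not isolated), via lithium 2-silylphenoxide 10 (not isolated)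
Conditions: HN(SiMe3)2, THF, 70 °C, then evaporate; n-BuLi, THF, −78 °C; Tf2O, −78 °C → rt
Reagents that add atoms: hexamethyldisilazane, C[Si](C)(C)N[Si](C)(C)C; trifluoromethanesulfonic anhydride, O=S(=O)(OS(=O)(=O)C(F)(F)F)C(F)(F)F
Why: O-silylation, then bromine–lithium exchange that triggers a 1,3 oxygen-to-carbon silyl shift (retro-Brook rearrangement) to phenoxide 10, which is trapped as its triflate, the standard entry to o-silylaryl triflates.

Step 6
Reactants: 12 3,4-bis(benzyloxy)benzaldehyde
Product: 13 1,2-bis(benzyloxy)-4-(2,2-dibromovinyl)benzene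
Conditions: CBr4, PPh3, CH2Cl2, 0 °C
Reagents that add atoms: carbon tetrabromide, BrC(Br)(Br)Br
Why: First stage of the Corey–Fuchs reaction, a Wittig olefination by the ylide Ph3P=CBr2 formed in the flask.

Step 7
Reactants: 13 1,2-bis(benzyloxy)-4-(2,2-dibromovinyl)benzene
Product: 16 3-[3,4-bis(benzyloxy)phenyl]propiolic acid, via lithium acetylide 14 (not isolated), via lithium propiolate 15 (not isolated)
Conditions: n-BuLi (2.2 equiv), THF, −78 °C; CO2 (g), −78 °C → rt; aq HCl
Reagents that add atoms: carbon dioxide, O=C=O
Why: Second stage of the Corey–Fuchs reaction (bromine–lithium exchange, Fritsch–Buttenberg–Wiechell shift and deprotonation to acetylide 14), followed by carboxylation of the acetylide and acidification, with the benzyl ethers inert at −78 °C.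

Step 8
Reactants: 11 3,4,5,6-tetramethoxy-2-(trimethylsilyl)phenyl trifluoromethanesulfonate (1.5 equiv); 16 3-[3,4-bis(benzyloxy)phenyl]propiolic acid
Product: 19 3',4'-bis(benzyloxy)-5,6,7,8-tetramethoxyflavone, via 3,4,5,6-tetramethoxybenzyne 17 (not isolated), via o-hydroxyaryl ynone 18 (not isolated)
Conditions: CsF (4 equiv), THF, 125 °C, sealed tube
Reagents that add atoms: none
Why: Fluoride attacks silicon in 11 and expels triflate to give aryne 17 and also deprotonates 16; the carboxylate oxygen adds to the aryne (C8a–O1), the aryl anion so formed attacks the neighbouring acyl carbon (C4a–C4), and the four-membered adduct opens to ynone 18 as its caesium phenoxide. This is the known insertion of arynes into the C–O bond of carboxylic acids to give o-hydroxyaryl ketones, which with arylpropiolic acids runs on to flavones. Ring C then closes by 6-endo-dig oxa-Michael addition of the phenoxide to the β-carbon of the ynone (O1–C2), and protonation at C3 gives 19; no stereocentre is formed. The aryne addition needs no regiocontrol, because 17 has a mirror plane through its reactive bond and both termini are the same. The 6-endo closure must win over 5-exo closure to the aurone, and the polarisation of the conjugated ynone under metal-free basic conditions secures this. Acyl transfer must also outrun protonation of the aryl anion to the aryl ester, which the aprotic medium, the high temperature and the intramolecular delivery favour.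

Step 9
Reactants: 19 3',4'-bis(benzyloxy)-5,6,7,8-tetramethoxyflavone
Product: 21 3',4'-bis(benzyloxy)-3-hydroxy-5,6,7,8-tetramethoxyflavone, via flavone 2,3-epoxide 20 (not isolated)
Conditions: DMDO (acetone solution, excess), CH2Cl2, 0 °C → rt; then p-TsOH·H2O (cat.), CH2Cl2, rt
Reagents that add atoms: dimethyldioxirane, CC1(C)OO1
Why: Electrophilic epoxidation of the enol-ether-like C2=C3 bond (feasible because C5 bears a methyl ether and not a hydrogen-bonded hydroxyl), then acid-catalysed opening of 20 at C2 and loss of H3 to restore the pyranone as the 3-hydroxyflavone, which erases both stereocentres of the racemic epoxide.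

Step 10
Reactants: 21 3',4'-bis(benzyloxy)-3-hydroxy-5,6,7,8-tetramethoxyflavone
Product: 22 3,5,3',4'-tetrahydroxy-6,7,8-trimethoxyflavone
Conditions: BCl3 (excess), C6HMe5, CH2Cl2, −78 °C → 0 °C; then MeOH/H2O
Reagents that add atoms: none
Why: BCl3 ionises the two aryl benzyl ethers at low temperature while pentamethylbenzene traps the benzyl cation by Friedel–Crafts alkylation, and on warming boron held between C4=O and the peri 5-methoxy oxygen activates only that methyl group for attack by chloride, so the 6-, 7- and 8-methyl ethers stay.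

**Compound list**

1 | 2,3,4-trimethoxybenzaldehyde | COc1ccc(C=O)c(OC)c1OC | starting material
2 | 2,3,4-trimethoxyphenyl formate | COc1ccc(OC=O)c(OC)c1OC | intermediate
3 | 2,3,4-trimethoxyphenol | COc1ccc(O)c(OC)c1OC | intermediate
4 | 1,2,3,4-tetramethoxybenzene | COc1ccc(OC)c(OC)c1OC | intermediate
5 | (2,3,4,5-tetramethoxyphenyl)lithium | [Li]c1cc(OC)c(OC)c(OC)c1OC | intermediate
6 | lithium trimethoxy(2,3,4,5-tetramethoxyphenyl)borate | [Li+].CO[B-](OC)(OC)c1cc(OC)c(OC)c(OC)c1OC | intermediate
7 | 2,3,4,5-tetramethoxyphenol | COc1cc(O)c(OC)c(OC)c1OC | intermediate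
8 | 2-bromo-3,4,5,6-tetramethoxyphenol | COc1c(OC)c(OC)c(O)c(Br)c1OC | intermediate
9 | (2-bromo-3,4,5,6-tetramethoxyphenoxy)trimethylsilane | COc1c(OC)c(OC)c(O[Si](C)(C)C)c(Br)c1OC | intermediate
10 | lithium 3,4,5,6-tetramethoxy-2-(trimethylsilyl)phenoxide | [Li+].COc1c(OC)c(OC)c([O-])c([Si](C)(C)C)c1OC | intermediate
11 | 3,4,5,6-tetramethoxy-2-(trimethylsilyl)phenyl trifluoromethanesulfonate | COc1c(OC)c(OC)c(OS(=O)(=O)C(F)(F)F)c([Si](C)(C)C)c1OC | intermediate
12 | 3,4-bis(benzyloxy)benzaldehyde | O=Cc1ccc(OCc2ccccc2)c(OCc2ccccc2)c1 | starting material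
13 | 1,2-bis(benzyloxy)-4-(2,2-dibromovinyl)benzene | BrC(Br)=Cc1ccc(OCc2ccccc2)c(OCc2ccccc2)c1 | intermediate
14 | {[3,4-bis(benzyloxy)phenyl]ethynyl}lithium | [Li]C#Cc1ccc(OCc2ccccc2)c(OCc2ccccc2)c1 | intermediate
15 | lithium 3-[3,4-bis(benzyloxy)phenyl]propiolate | [Li+].[O-]C(=O)C#Cc1ccc(OCc2ccccc2)c(OCc2ccccc2)c1 | intermediate
16 | 3-[3,4-bis(benzyloxy)phenyl]propiolic acid | OC(=O)C#Cc1ccc(OCc2ccccc2)c(OCc2ccccc2)c1 | intermediate
17 | 3,4,5,6-tetramethoxybenzyne | COC1=C(OC)C(OC)=C(OC)C#C1 | intermediate
18 | 3-[3,4-bis(benzyloxy)phenyl]-1-(2-hydroxy-3,4,5,6-tetramethoxyphenyl)prop-2-yn-1-one (present as its caesium phenoxide) | COc1c(OC)c(OC)c(C(=O)C#Cc2ccc(OCc3ccccc3)c(OCc3ccccc3)c2)c(O)c1OC | intermediate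
19 | 3',4'-bis(benzyloxy)-5,6,7,8-tetramethoxyflavone | COc1c(OC)c(OC)c2c(=O)cc(-c3ccc(OCc4ccccc4)c(OCc4ccccc4)c3)oc2c1OC | intermediate
20 | 3',4'-bis(benzyloxy)-5,6,7,8-tetramethoxyflavone 2,3-epoxide (racemic, cis-fused; one enantiomer drawn) | COc1c(OC)c(OC)c2C(=O)[C@H]3O[C@@]3(c4ccc(OCc5ccccc5)c(OCc5ccccc5)c4)Oc2c1OC | intermediate
21 | 3',4'-bis(benzyloxy)-3-hydroxy-5,6,7,8-tetramethoxyflavone | COc1c(OC)c(OC)c2c(=O)c(O)c(-c3ccc(OCc4ccccc4)c(OCc4ccccc4)c3)oc2c1OC | intermediate
22 | 3,5,3',4'-tetrahydroxy-6,7,8-trimethoxyflavone | COc1c(OC)c(O)c2c(=O)c(O)c(-c3ccc(O)c(O)c3)oc2c1OC | target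

**Step count**

Total: 10 steps. Longest linear sequence: 8 steps (steps 1, 2, 3, 4, 5, 8, 9, 10).

**Steps most likely to fail**

1. Step 8. The aryl anion may be protonated before it reaches the acyl carbon, which stops the sequence at O-arylation. The caesium propiolate may also lose CO2 at 125 °C before it meets the aryne, and part of the phenoxide may close in the 5-exo mode. The fallback builds ring C by the classical chalcone route, from 7 and 12 back to 19. Phenol 7 should be C-acetylated at its single free ortho position (AcOH, BF3·OEt2, 80 °C) to give 1-(2-hydroxy-3,4,5,6-tetramethoxyphenyl)ethan-1-one F1. Claisen–Schmidt condensation of this ketone with aldehyde 12 (KOH, EtOH, rt) should give the 2'-hydroxychalcone F2. Oxidative cyclisation of the chalcone (I2 cat., DMSO, 130 °C) should then give flavone 19.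

2. Step 4. The very electron-rich phenol may be attacked at the methoxy-bearing carbon para to the hydroxyl group and oxidised towards a quinone instead of being brominated at the ortho carbon. The fallback installs silicon by directed metalation, with no bromination and no retro-Brook shift, from 7 back to 11. Phenol 7 and isopropyl isocyanate (Et3N cat., CH2Cl2) should give the N-isopropylcarbamate F3. Temporary N-silylation and ortho-lithiation at the only ortho hydrogen (TMSOTf, TMEDA, Et2O; n-BuLi, −78 °C), quench with TMSCl and aqueous work-up should give the ortho-silyl carbamate F4. Cleavage of the carbamate (DBU, Et2NH, MeCN, 40 °C) should free 3,4,5,6-tetramethoxy-2-(trimethylsilyl)phenol F5, which is triflated in the same flask with PhNTf2 to give 11.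

3. Step 10. Demethylation may go past C5 to the neighbouring 6-methoxy group once the 5-O-borate has formed, or stop short at C5 because boron is tied up by the 3-hydroxyl and catechol oxygens. Benzyl cations that escape the scavenger may also alkylate the electron-rich rings. The fallback separates the two cleavages, from 21 to 22. Hydrogenolysis of 21 (H2, 1 atm, Pd(OH)2/C, THF/MeOH, rt) should give 3,3',4'-trihydroxy-5,6,7,8-tetramethoxyflavone F6. Chelation-controlled cleavage of the 5-methyl ether with AlCl3 in MeCN at 50 °C, followed by dilute aqueous HCl, should give 22.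

**Further compounds**

F1 | step 8 | 1-(2-hydroxy-3,4,5,6-tetramethoxyphenyl)ethan-1-one | CC(=O)c1c(O)c(OC)c(OC)c(OC)c1OC
F2 | step 8 | (E)-3-[3,4-bis(benzyloxy)phenyl]-1-(2-hydroxy-3,4,5,6-tetramethoxyphenyl)prop-2-en-1-one | COc1c(OC)c(OC)c(C(=O)/C=C/c2ccc(OCc3ccccc3)c(OCc3ccccc3)c2)c(O)c1OC
F3 | step 4 | 2,3,4,5-tetramethoxyphenyl N-(propan-2-yl)carbamate | CC(C)NC(=O)Oc1cc(OC)c(OC)c(OC)c1OC
F4 | step 4 | 2,3,4,5-tetramethoxy-6-(trimethylsilyl)phenyl N-(propan-2-yl)carbamate | CC(C)NC(=O)Oc1c([Si](C)(C)C)c(OC)c(OC)c(OC)c1OC
F5 | step 4 | 3,4,5,6-tetramethoxy-2-(trimethylsilyl)phenol | COc1c(OC)c(OC)c(O)c([Si](C)(C)C)c1OC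
F6 | step 10 | 3,3',4'-trihydroxy-5,6,7,8-tetramethoxyflavone | COc1c(OC)c(OC)c2c(=O)c(O)c(-c3ccc(O)c(O)c3)oc2c1OC
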